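**Retrosynthetic overview**
1. GA43 (15) ⇐ saponification and oxidative C19–C20 cleavage of the 19,20-diketone 13 ⇐ bridged cyclopentanone 10 (C4–C19(=O)–C20H2–C10).
2. 10 ⇐ radical opening of cyclopropyl ketone 8 ⇐ key step: intramolecular [2+1] cycloaddition of the C19 diazo ketone 7 onto the Δ1(10) alkene, which makes the C10–C20 bond on the α-face.
3. 7 ⇐ acid 5 ⇐ anti SN2′ opening of the allylic 19→10 lactone by the neighbouring 3β-O-Boc group (sets the 2β-oxygen) ⇐ gibberellic acid 1.
4. Ring order: rings A–D and seven of the nine stereocentres are bought in 1 (C2 is set from C3, C10 is re-set from C4). The lactone is opened in step 4, the cyclopropane and cyclopentanone close together in step 6, the cyclopropane is opened in step 7 and the cyclopentanone is cut in step 10.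

Assumption: gibberellic acid (GA3), a bulk fermentation product, is taken as the cheap commercial chiral starting material; the target gibberellin is written GA43; atoms carry the usual gibberellin numbers, α is the face of C19/C20 and β the face of the 3-OH and H5. The route is a paper proposal; nothing here has been run.

**Step 1**
Reactants: 1 gibberellic acid (GA3)
Product: 2 GA3 7-methyl ester
Conditions: CH2N2, Et2O/MeOH, 0 °C
Reagents that add atoms: diazomethane C=[N+]=[N-]
Why: Esterification of the C7 acid by O-methylation with diazomethane under neutral conditions, which spares the base-labile allylic lactone and touches no stereocentre.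

**Step 2**
Reactants: 2 GA3 7-methyl ester
Product: 3 3-O-Boc GA3 7-methyl ester
Conditions: Boc2O, DMAP (cat.), MeCN, rt
Reagents that add atoms: di-tert-butyl dicarbonate CC(C)(C)OC(=O)OC(=O)OC(C)(C)C
Why: DMAP-catalysed O-acylation (carbonate formation) of the secondary allylic 3β-OH, while the tertiary bridgehead 13-OH does not react.

**Step 3**
Reactants: 3 3-O-Boc GA3 7-methyl ester
Product: 4 3-O-Boc 13-O-(methoxyoxalyl) GA3 7-methyl ester
Conditions: ClCOCO2Me, pyridine, DMAP (cat.), CH2Cl2, 0 °C → rt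
Reagents that add atoms: methyl chlorooxoacetate COC(=O)C(=O)Cl
Why: O-acylation of the remaining tertiary 13-OH to the methyl oxalate, which both arms C13 for radical deoxygenation and protects this allylic alcohol from acid-induced rearrangement in step 4.

**Step 4**
Reactants: 4 3-O-Boc 13-O-(methoxyoxalyl) GA3 7-methyl ester
Product: 5 2β,3β-cyclic carbonate Δ1(10)-ene 19-carboxylic acid (7-methyl ester; 13-O-methoxyoxalyl)
Conditions: BF3·OEt2 (0.3 equiv), 4 Å MS, CH2Cl2, −40 → −10 °C; pH 4 buffer
Reagents that add atoms: none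
Why: Lewis-acid ionisation of the tertiary allylic lactone with neighbouring-group participation (anti SN2′ allylic substitution): the Boc carbonyl oxygen on the β-face can only reach C2 from that face, so loss of isobutylene gives the cis-2β,3β-carbonate, the Δ1(10) alkene and the free C19 acid.

**Step 5**
Reactants: 5 2β,3β-cyclic carbonate Δ1(10)-ene 19-carboxylic acid
Product: 7 diazo ketone (C4–CO–CHN2 at C19), via acid chloride 6 (not isolated)
Conditions: Me2C=C(Cl)NMe2, CH2Cl2, 0 °C → rt; then CH2N2 (excess), Et2O, 0 °C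
Reagents that add atoms: diazomethane C=[N+]=[N-]
Why: Neutral acid chloride formation with the chloroenamine followed by acylation of diazomethane (first stage of the Arndt–Eistert sequence); C4 is quaternary, so no ketene can form and no stereocentre is at risk.

**Step 6**
Reactants: 7 diazo ketone
Product: 8 cyclopropyl ketone (C20 bonded to C19, C10 and C1 on the α-face)
Conditions: Cu(acac)2 (5 mol %), toluene, 80 °C, slow addition
Reagents that add atoms: none
Why: Intramolecular carbenoid [2+1] cycloaddition (cyclopropanation) onto the Δ1(10) alkene; the tether hangs from the α-axial C19, so C20 is delivered to C10 from the α-face, cis to C19, and the quaternary C10 stereocentre is set by C4.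

**Step 7**
Reactants: 8 cyclopropyl ketone
Product: 10 bridged ketone (C4–C19(=O)–C20H2–C10; C1 is CH2; 13-deoxy), via tributylstannyl enolate 9 (not isolated)
Conditions: Bu3SnH (3 equiv), AIBN (cat.), toluene, 110 °C; aqueous work-up
Reagents that add atoms: none
Why: One tin hydride radical chain does two jobs: the oxalate is cleaved to the C13 bridgehead radical, which takes up H with the ring geometry fixed, and the O-stannyl ketyl opens the cyclopropylcarbinyl system at C20–C1, the bond aligned with the carbonyl π system. The C1 radical is quenched by H-atom transfer, not reduced to a carbanion, so the C2 carbonate is not eliminated.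

**Step 8**
Reactants: 10 bridged ketone
Product: 12 20-hydroxy-19-ketone (C20 epimers), via potassium enolate 11 (not isolated)
Conditions: KN(SiMe3)2 (1.1 equiv), THF, −78 °C; then 2-(phenylsulfonyl)-3-phenyloxaziridine (racemic), −78 °C; AcOH
Reagents that add atoms: 2-(phenylsulfonyl)-3-phenyloxaziridine O=S(=O)(c1ccccc1)N1OC1c1ccccc1
Why: Enolate hydroxylation with an N-sulfonyloxaziridine (Davis oxidation); the ketone can only enolise toward C20 because C4 is quaternary, and the new C20 carbinol centre is erased in step 9.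

**Step 9**
Reactants: 12 20-hydroxy-19-ketone
Product: 13 19,20-diketone
Conditions: Dess–Martin periodinane, CH2Cl2, rt
Reagents that add atoms: none
Why: Dess–Martin oxidation of the α-ketol to the non-enolisable bridged 1,2-diketone (a camphorquinone-type system), leaving both alkenes untouched.

**Step 10**
Reactants: 13 19,20-diketone
Product: 15 GA43 (the target triacid), via dipotassium dicarboxylate 14 (not isolated)
Conditions: 30 % H2O2, KOH, THF/H2O, 0 °C; then KOH, MeOH/H2O, 70 °C; then aq. HCl to pH 3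
Reagents that add atoms: hydrogen peroxide OO; potassium hydroxide [K+].[OH-]
Why: Alkaline hydrogen peroxide cleavage of the 1,2-diketone (Baeyer–Villiger-type, through the cyclic anhydride) gives the C19 and C20 carboxylates, then saponification removes the carbonate and the C7 methyl ester. C19 is already a carboxylate when the 3-oxygen is freed, so no retro-aldol epimerisation at C3 can occur.

**Compound list**
1 | gibberellic acid (GA3) | C=C1C[C@]23C[C@@]1(O)CC[C@H]2[C@]14C=C[C@H](O)[C@@](C)(C(=O)O4)[C@H]1[C@@H]3C(=O)O | starting material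
2 | GA3 7-methyl ester | C=C1C[C@]23C[C@@]1(O)CC[C@H]2[C@]14C=C[C@H](O)[C@@](C)(C(=O)O4)[C@H]1[C@@H]3C(=O)OC | intermediate
3 | 3-O-Boc GA3 7-methyl ester | C=C1C[C@]23C[C@@]1(O)CC[C@H]2[C@]14C=C[C@H](OC(=O)OC(C)(C)C)[C@@](C)(C(=O)O4)[C@H]1[C@@H]3C(=O)OC | intermediate
4 | 3-O-Boc 13-O-(methoxyoxalyl) GA3 7-methyl ester | C=C1C[C@]23C[C@@]1(OC(=O)C(=O)OC)CC[C@H]2[C@]14C=C[C@H](OC(=O)OC(C)(C)C)[C@@](C)(C(=O)O4)[C@H]1[C@@H]3C(=O)OC | intermediate
5 | 2β,3β-cyclic carbonate Δ1(10)-ene 19-carboxylic acid (7-methyl ester; 13-O-methoxyoxalyl) | C=C1C[C@]23C[C@@]1(OC(=O)C(=O)OC)CC[C@H]2C1=C[C@@H]4OC(=O)O[C@@H]4[C@@](C)(C(=O)O)[C@H]1[C@@H]3C(=O)OC | intermediate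
6 | C19 acid chloride of 5 | C=C1C[C@]23C[C@@]1(OC(=O)C(=O)OC)CC[C@H]2C1=C[C@@H]4OC(=O)O[C@@H]4[C@@](C)(C(=O)Cl)[C@H]1[C@@H]3C(=O)OC | intermediate (not isolated)
7 | diazo ketone (C4–CO–CHN2) | C=C1C[C@]23C[C@@]1(OC(=O)C(=O)OC)CC[C@H]2C1=C[C@@H]4OC(=O)O[C@@H]4[C@@](C)(C(=O)C=[N+]=[N-])[C@H]1[C@@H]3C(=O)OC | intermediate
8 | cyclopropyl ketone (C20 on C19, C10α and C1α) | C=C1C[C@]23C[C@@]1(OC(=O)C(=O)OC)CC[C@H]2[C@]15[C@@H]6[C@@H]4OC(=O)O[C@@H]4[C@@](C)(C(=O)[C@H]56)[C@H]1[C@@H]3C(=O)OC | intermediate
9 | tributylstannyl enolate of 10 | C=C1C[C@]23C[C@H]1CC[C@H]2[C@]15C[C@@H]4OC(=O)O[C@@H]4[C@@](C)(C(O[Sn](CCCC)(CCCC)CCCC)=C5)[C@H]1[C@@H]3C(=O)OC | intermediate (not isolated)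
10 | bridged ketone (C4–C19(=O)–C20H2–C10; 13-deoxy) | C=C1C[C@]23C[C@H]1CC[C@H]2[C@]15C[C@@H]4OC(=O)O[C@@H]4[C@@](C)(C(=O)C5)[C@H]1[C@@H]3C(=O)OC | intermediate
11 | potassium enolate of 10 | C=C1C[C@]23C[C@H]1CC[C@H]2[C@]15C[C@@H]4OC(=O)O[C@@H]4[C@@](C)(C([O-])=C5)[C@H]1[C@@H]3C(=O)OC.[K+] | intermediate (not isolated)
12 | 20-hydroxy-19-ketone (C20 epimers; that centre is left open in the SMILES because step 9 erases it) | C=C1C[C@]23C[C@H]1CC[C@H]2[C@]15C[C@@H]4OC(=O)O[C@@H]4[C@@](C)(C(=O)C5O)[C@H]1[C@@H]3C(=O)OC | intermediate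
13 | 19,20-diketone | C=C1C[C@]23C[C@H]1CC[C@H]2[C@]15C[C@@H]4OC(=O)O[C@@H]4[C@@](C)(C(=O)C5=O)[C@H]1[C@@H]3C(=O)OC | intermediate
14 | dipotassium 19,20-dicarboxylate (2β,3β-carbonate; 7-methyl ester) | C=C1C[C@]23C[C@H]1CC[C@H]2[C@]1(C(=O)[O-])C[C@@H]4OC(=O)O[C@@H]4[C@@](C)(C(=O)[O-])[C@H]1[C@@H]3C(=O)OC.[K+].[K+] | intermediate (not isolated)
15 | GA43 (the target: 2β,3β-dihydroxy C20-gibberellin with free carboxylic acids at C7, C19 and C20 and the 16(17)-exocyclic alkene) | C=C1C[C@]23C[C@H]1CC[C@H]2[C@]1(C(=O)O)C[C@H](O)[C@H](O)[C@@](C)(C(=O)O)[C@H]1[C@@H]3C(=O)O | target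

**Totals**
Total step count: 10. Longest linear sequence: 10 steps (fully linear from 1).

**Three steps most likely to fail**

Step 4 (neighbouring-group SN2′ opening; untested on this substrate). The Lewis acid may only strip the Boc group, or the freed C19 acid may displace the new allylic carbonate and drain material into the 19→2α isolactone. The fallback sets out from compound 3 and puts the oxygen on C2 through boron. A monovalent-copper-catalysed anti SN2′ borylation of the allylic lactone (B2pin2, CuCl, Xantphos, KOtBu, THF) attacks C2 from the β-face and frees the C19 acid, giving 2β-pinacolboryl acid F1. NaBO3·4H2O (THF/H2O) oxidises the C–B bond with retention to 2β-hydroxy acid F2. NaH (THF, 0 °C) lets the 2β-alkoxide close onto the neighbouring Boc group with loss of tert-butanol to give carbonate 13-alcohol F3. Methyl chlorooxoacetate/pyridine (the mixed anhydride at C19 hydrolyses on work-up) then returns to compound 5.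

Step 6 (carbenoid cycloaddition). The copper carbenoid may give C–H insertion (C6–H) or dimer instead of the cyclopropane. The fallback sets out from compound 7 and uses no metal. Warming in toluene (80–100 °C, dark) lets the diazo ketone add across the Δ1(10) alkene as a 1,3-dipole to give 1-pyrazoline F4 (C20 on C10, nitrogen on C1, both on the α-face). Irradiation (350 nm, benzene) then extrudes nitrogen and returns to compound 8.

Step 7 (double-duty tin hydride step). The stannyl ketyl may fail to open the ring, so that only the oxalate is lost. Samarium diiodide or dissolving metal are not used, because they would take C1 to a carbanion and eliminate the C2 carbonate. The fallback sets out from compound 8 and opens the ring by a polar route first. MgI2 (Et2O/toluene, rt) adds iodide in a homo-conjugate fashion to C1 from the β-face, breaking the same C20–C1 bond, to give 1β-iodo ketone F5. Bu3SnH/AIBN (benzene, 80 °C) then removes the iodine and the 13-oxalate by radical chains and returns to compound 10.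

**Further compounds**
F1 | step 4 | 2β-pinacolboryl 3β-O-Boc Δ1(10)-ene 19-carboxylic acid (13-OH; 7-methyl ester) | C=C1C[C@]23C[C@@]1(O)CC[C@H]2C1=C[C@H](B4OC(C)(C)C(C)(C)O4)[C@H](OC(=O)OC(C)(C)C)[C@@](C)(C(=O)O)[C@H]1[C@@H]3C(=O)OC
F2 | step 4 | 2β-hydroxy 3β-O-Boc Δ1(10)-ene 19-carboxylic acid (13-OH; 7-methyl ester) | C=C1C[C@]23C[C@@]1(O)CC[C@H]2C1=C[C@H](O)[C@H](OC(=O)OC(C)(C)C)[C@@](C)(C(=O)O)[C@H]1[C@@H]3C(=O)OC
F3 | step 4 | 2β,3β-cyclic carbonate Δ1(10)-ene 19-carboxylic acid with free 13-OH (7-methyl ester) | C=C1C[C@]23C[C@@]1(O)CC[C@H]2C1=C[C@@H]4OC(=O)O[C@@H]4[C@@](C)(C(=O)O)[C@H]1[C@@H]3C(=O)OC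
F4 | step 6 | 1-pyrazoline (C20 on C10α; N on C1α; 19-ketone) | C=C1C[C@]23C[C@@]1(OC(=O)C(=O)OC)CC[C@H]2[C@]15[C@@H]6[C@@H]4OC(=O)O[C@@H]4[C@@](C)(C(=O)[C@H]5N=N6)[C@H]1[C@@H]3C(=O)OC
F5 | step 7 | 1β-iodo bridged ketone (13-O-methoxyoxalyl) | C=C1C[C@]23C[C@@]1(OC(=O)C(=O)OC)CC[C@H]2[C@]15[C@H](I)[C@@H]4OC(=O)O[C@@H]4[C@@](C)(C(=O)C5)[C@H]1[C@@H]3C(=O)OC
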